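1. I compared two amounts.

| flask | X | G | D | E | remark | time |
|---|---|---|---|---|---|---|
| midnight | 0.0014 M | 0.18 M | 85 µM | 0.20 mM | run made earlier |  |
| noon | 0.15 M | 0.18 M | 85 µM | 0.20 mM | run made earlier |  |
| west | 0.0012 M | 0.180 M | 85 µM | 0.20 mM |  | 4.0 min |
| south | 0.0040 M | 0.180 M | 85 µM | 0.20 mM |  | 4.0 min |
| north-west | 0.012 M | 0.180 M | 85 µM | 0.20 mM |  | 4.0 min |
| north-east | 0.030 M | 0.180 M | 85 µM | 0.20 mM |  | 4.0 min |
| south-west | 0.10 M | 0.180 M | 85 µM | 0.20 mM |  | 4.0 min |

| run | time / min | L / % | J / % |
|---|---|---|---|
| midnight | 0.667 | 8.1 | 0.3 |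
| midnight | 1.33 | 10.0 | 0 |
| midnight | 2.00 | 16.7 | 1.1 |
| midnight | 2.50 | 19.7 | 1.9 |
| midnight | 3.00 | 20.9 | 3.6 |
| midnight | 4.00 | 25.9 | 4.5 |
| noon | 0.333 | 3.5 | 0.4 |
| noon | 0.500 | 4.8 | 0.1 |
| noon | 0.833 | 6.8 | 0 |
| noon | 1.33 | 10.6 | 1.1 |
| noon | 2.50 | 18.8 | 0.9 |
| noon | 4.00 | 27.4 | 4.0 |

(standard deviation of a reading: 1 percentage point)

1. amount of L at the end, in percent of the X charged for west, south, north-west, north-east, south-west, in this order
2. how that number moves from the first to the last of them (hardly changes / rises, then falls / rises all the way / falls, then rises / falls all the way)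

- "hardly changes" means that all values lie within two and a half points (for a concentration: within two and a half percent of the largest)

2. The two amounts were the concentrations of L at 4.00 min in the midnight run and at 4.00 min in the noon run: 0.363 mM and 41.1 mM.

3. They were the last L readings of the two earlier runs, which differ in the charge of X and have the same G, D and E. The new charges run from 0.0012 M, just under the midnight charge, to 0.10 M, under the noon charge.

4. The amounts stood in the ratio 113, and the charges in the ratio 107. From these I took the charge exponent s, the percent change of the L percentage per percent change in the charge of X: s = 0.0120.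

5. The two percentages differ by 1.5 percentage points, and each carries a scatter of 1 point. So I read s as close to zero, the mark of pseudo-first-order behaviour in X.

6. With s, I reckoned 25.9% for west and 27.3% for south-west. That is a span of 1.4 points, so I committed to a flat row.

7. The forecast gave 26.7% for west and 26.7% for south-west, with the shape "hardly changes": “The percentage should hardly change.”

8. The flasks gave 26.6% in west and 26.7% in south-west, and the shape was "hardly changes".

    E + L ⇌ Z (K = 2.22 M⁻¹, k = 1330 M⁻¹ min⁻¹)
    L → Q (k = 0.0474 min⁻¹)
    X + D ⇌ D + L (K = 9.20, k = 1250 M⁻¹ min⁻¹)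
    G + Z → E + J (k = 1230 M⁻¹ min⁻¹)

9. In west at the asked time, the relaxation half-life of E + L and Z was 0.0693 s, shorter than the 5.88 min of X + D and D + L, and K1 times the starting [E] was 4.4 × 10⁻⁴, with Z at 0.0516% of the E charged. Carried from west with s, the reckoning gave 27.7% for north-east, where the flask gave 26.6%, and in south-west Z held 4.17% of the E charged at 4.00 min.

The runs were computed with constants of no real substance; scatter was added.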